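The balance of a closed flask is the fixed point of these minutes: whatever Q is charged stays there in some form, so the part still unmade and the part made sum to 100 percent, and the meeting agreed to follow the logarithm of the unmade part.

| flask | Q | X | temperature | remark | time |
|---|---|---|---|---|---|
| noon | 0.028 M | 0.060 M | 35 °C | run made earlier |  |
| dusk | 0.044 M | 0.060 M | 85 °C | run made earlier |  |
| delta | 0.020 M | 0.0600 M | 130 °C |  | 4.0 min |
| theta | 0.020 M | 0.0600 M | 100 °C |  | 4.0 min |
| beta | 0.020 M | 0.0600 M | 40 °C |  | 4.0 min |
| eta | 0.020 M | 0.0600 M | 70 °C |  | 4.0 min |

- noon (time / min: L / %): 20.0: 2.6; 60.0: 14.8; 90.0: 23.9; 150: 38.7; 240: 52.7; 300: 60.2; 360: 65.0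
- dusk (time / min: L / %): 2.50: 19.5; 4.00: 27.6; 6.00: 34.1; 8.00: 38.0; 12.0: 41.4; 20.0: 42.3; 30.0: 42.3

(readings scatter by 0.3 percentage points)

- the best flask by amount of L, in percent of the Q charged; "all alike" if 1.5 percentage points covers them all (delta / theta / beta / eta / all alike)
- amount of L at the end, in percent of the Q charged, delta
- amount of L at the end, in percent of the Q charged, theta
- amount of L at the end, in percent of the Q charged, beta
- amount of L at the end, in percent of the Q charged, eta



The first speaker took noon past its lag, where L climbs from 14.8 % to 38.7 %, and reported that the unmade part, taken as what L lacks of the charge, falls there with a constant of 0.00366 /min. The second took the first dusk reading, 19.5 % at 2.50 min, and reported 0.0868 /min, warning that the lag counts against this figure.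

Another member then went to powers of ten: the two constants, read at the same charge of X, stand 1.38 decades apart, and she named the decades of rate per unit of inverse temperature the decade slope, 3040 K. Carried from dusk to delta, this slope lifts the constant by 0.946 decades, and constant times time gives a making count of 3.06, which leaves 4.67 % unmade, while theta's count of 0.760 leaves 46.7 %.

The chair objected that the last dusk reading stands at 42.3 % while noon, which differs in temperature and in its charge of Q, has reached 65.0 %, a higher figure, so part of what is made may leave L. The meeting therefore applied the plateau as read at dusk as the share of what is made that stays L, which gave as its own estimate delta 40.3 % and theta 22.5 %, and it minuted delta as ahead of theta.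

The forecast differed, putting theta first with delta 20 %, theta 32 %, beta 0.5 % and eta 14 %, on the ground that “the ceiling falls with temperature”.

The flasks gave delta as best, with delta 67.0 %, theta 39.6 %, beta 0.328 % and eta 13.8 %.

    Q → G (k = 0.290 /s, Ea = 89.0 kJ/mol)
    X + G → L (k = 0.0720 /M/s, Ea = 60.0 kJ/mol)
    L ⇌ E (K = 0.860, k = 0.00520 /s, Ea = 103 kJ/mol, ΔH = −28.0 kJ/mol)
    (constants at 100 °C)

In delta, Q passed into G with a half-life of 0.28 s at 0.00472 min, and X + G into L then ran, with Q, the limiting reagent, at 0 % by 4.00 min and X, in percent of its own charge, falling from 72.3 % at 2.00 min to 67.9 % at 4.00 min, while L and E relaxed by their own step, both ways together, with a half-life of 0.0573 min, shorter than the flask's time, and G ended at 3.70 % against the 4.67 % unmade by the decade slope. In theta, X + G into L was still running at 4.00 min, with G at 40.6 % against 46.7 % by the same slope, and L at 39.6 %.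

The readings stem from a simulated flask from invented constants; scatter was added.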